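**Retrosynthetic overview**

1. Target 12 is ring A: C1(=O), C2 (nonadecyl), C3–H, C4(=O), C5–H, C6–H. The plan rests on the C4 carbonyl and the bare C5=C6 edge, read as a ketene carbon and an ethynyl group on C1, with C1–C2–C3–C4 already joined in a four-membered ring.
2. Disconnect C4–C5: 12 ⇐ 4-ethynyl-4-hydroxy-3-nonadecylcyclobutenone 9, by thermal opening of the four-membered ring and six-membered reclosure.
3. Disconnect C1–C6: 9 ⇐ ethynylmagnesium bromide 8 + 3-nonadecylcyclobutenedione 7.
4. Disconnect C2–chain: 7 ⇐ diisopropyl squarate 2 + the Grignard reagent of 1-bromononadecane 1, with the surplus isopropoxy group exchanged for hydrogen by hydride addition and acid.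
5. Ring order: the four-membered ring is bought as the squarate; ring A is the only ring formed, in the last step.

Key step: step 5

Remark: 12 is achiral; the single stereocentres of 4, 6 and 9 form racemic and are all erased later, so no stereocontrol is needed.

**Route**

Step 1
Reactants: 1 1-bromononadecane; 2 diisopropyl squarate (3,4-di(propan-2-yloxy)cyclobut-3-ene-1,2-dione)
Product: 4 4-hydroxy-4-nonadecyl-2,3-di(propan-2-yloxy)cyclobut-2-en-1-one (racemic), via nonadecylmagnesium bromide 3 (not isolated)
Conditions: Mg, I2 (cat.), THF, 50 °C; then add to 2 (1.05 equiv of 3), THF, −78 → −30 °C; sat. aq NH4Cl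
Reagents that add atoms: none
Why: Grignard formation and 1,2-addition of the alkylmagnesium bromide to one ketone of the squarate ester is the standard squarate monoaddition, the magnesium alkoxide formed shielding the remaining vinylogous ester carbonyl from a second attack; the new carbinol centre forms racemic and is erased in step 2.

Step 2
Reactants: 4 4-hydroxy-4-nonadecyl-2,3-di(propan-2-yloxy)cyclobut-2-en-1-one
Product: 5 3-nonadecyl-4-(propan-2-yloxy)cyclobut-3-ene-1,2-dione
Conditions: conc. HCl (cat.), CH2Cl2, rt
Reagents that add atoms: water (O)
Why: Acid-catalysed rearrangement of a squarate monoadduct: ionisation of the tertiary allylic hydroxyl gives a cyclobutenyl cation held as an oxocarbenium ion by the isopropoxy group next to the ketone, and capture by water with loss of isopropanol unveils the second carbonyl.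

Step 3
Reactants: 5 3-nonadecyl-4-(propan-2-yloxy)cyclobut-3-ene-1,2-dione
Product: 7 3-nonadecylcyclobut-3-ene-1,2-dione, via 4-hydroxy-3-isopropoxy-2-nonadecylcyclobutenone 6 (not isolated)
Conditions: LiAlH(OtBu)3 (1.05 equiv), THF, −40 °C; then 6 M HCl, CH2Cl2, rt
Reagents that add atoms: none
Why: Selective 1,2-reduction by the bulky hydride of the more electrophilic ketone carbonyl (the one beside the isopropoxy-bearing carbon, the other being a vinylogous ester), followed by acid-mediated vinylogous ester hydrolysis, enediol (acyloin) tautomerisation and β-elimination of water, is the hydride/acid route from 3-alkoxy-4-alkylcyclobutenediones to monosubstituted cyclobutenediones; the carbinol centre of 6 is racemic and is lost, and hydride attack at the other carbonyl would reach the same dione by allylic ionisation.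

Step 4
Reactants: 7 3-nonadecylcyclobut-3-ene-1,2-dione; 8 ethynylmagnesium bromide (0.5 M in THF, 1.1 equiv)
Product: 9 4-ethynyl-4-hydroxy-3-nonadecylcyclobut-2-en-1-one (racemic)
Conditions: THF, −78 → −40 °C; sat. aq NH4Cl
Reagents that add atoms: none
Why: 1,2-Addition of an alkynyl Grignard reagent to a cyclobutenedione at low temperature, expected mainly at the carbonyl attached to the alkyl-bearing ring carbon because the other carbonyl receives vinylogous donation from that alkyl-substituted alkene carbon; the carbinol centre forms racemic and vanishes in step 5, and any regioisomeric carbinol (ethynyl on the carbonyl beside the ring CH) would rearrange to the same quinone.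

Step 5
Reactants: 9 4-ethynyl-4-hydroxy-3-nonadecylcyclobut-2-en-1-one
Product: 12 2-nonadecylcyclohexa-2,5-diene-1,4-dione (2-nonadecyl-1,4-benzoquinone; target), via (E)-enynylketene 10 (not isolated), via phenoxyl-aryl diradical 11 (not isolated)
Conditions: p-xylene (0.01 M, degassed), reflux (138 °C), Ar
Reagents that add atoms: none
Why: Heating opens the strained cyclobutenone by conrotatory four-electron electrocyclic cleavage of the C(=O)–C(OH) bond, the hydroxyl rotating outward so that the ethynyl group of ketene 10 lies cis to the ketenyl group. The ketene carbon then bonds to the terminal alkyne carbon in a 6-endo-dig closure (a cycloaromatisation akin to that of enyne-allenes), forming the C4–C5 bond and ring A as diradical 11, and transfer of the hydroxyl hydrogen to the aryl radical carbon C6 should deliver quinone 12 without an oxidant. This is the Moore rearrangement of 4-alkynyl-4-hydroxycyclobutenones to 1,4-benzoquinones. No stereocentre is formed, and the racemic carbinol carbon of 9 becomes the C1 carbonyl. The step needs outward rotation of the hydroxyl, which the donor oxygen on the sp3 ring carbon secures, and six- over five-membered closure (5-exo-dig would lead to an alkylidenecyclopentenedione), which the unsubstituted alkyne terminus favours because it offers no radical-stabilising group. Release of four-ring strain and formation of the quinone make the sequence irreversible.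

**Compound list**

1 | 1-bromononadecane | CCCCCCCCCCCCCCCCCCCBr | starting material
2 | diisopropyl squarate (3,4-di(propan-2-yloxy)cyclobut-3-ene-1,2-dione) | CC(C)OC1=C(OC(C)C)C(=O)C1=O | starting material
3 | nonadecylmagnesium bromide | CCCCCCCCCCCCCCCCCCC[Mg]Br | intermediate
4 | 4-hydroxy-4-nonadecyl-2,3-di(propan-2-yloxy)cyclobut-2-en-1-one (racemic) | CCCCCCCCCCCCCCCCCCCC1(O)C(OC(C)C)=C(OC(C)C)C1=O | intermediate
5 | 3-nonadecyl-4-(propan-2-yloxy)cyclobut-3-ene-1,2-dione | CCCCCCCCCCCCCCCCCCCC1=C(OC(C)C)C(=O)C1=O | intermediate
6 | 4-hydroxy-2-nonadecyl-3-(propan-2-yloxy)cyclobut-2-en-1-one (racemic) | CCCCCCCCCCCCCCCCCCCC1=C(OC(C)C)C(O)C1=O | intermediate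
7 | 3-nonadecylcyclobut-3-ene-1,2-dione | CCCCCCCCCCCCCCCCCCCC1=CC(=O)C1=O | intermediate
8 | ethynylmagnesium bromide | C#C[Mg]Br | starting material
9 | 4-ethynyl-4-hydroxy-3-nonadecylcyclobut-2-en-1-one (racemic) | CCCCCCCCCCCCCCCCCCCC1=CC(=O)C1(O)C#C | intermediate
10 | (3E)-4-hydroxy-3-nonadecylhexa-1,3-dien-5-yn-1-one (enynylketene, ethynyl cis to the ketenyl group) | O=C=C/C(CCCCCCCCCCCCCCCCCCC)=C(\C#C)O | intermediate
11 | 4-hydroxy-3-nonadecylphenoxyl-5-yl diradical (oxygen-centred radical on C1–O, sigma radical on the ring carbon between C–OH and C–H) | [O]c1cc(CCCCCCCCCCCCCCCCCCC)c(O)[c]c1 | intermediate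
12 | 2-nonadecylcyclohexa-2,5-diene-1,4-dione (2-nonadecyl-1,4-benzoquinone) | CCCCCCCCCCCCCCCCCCCC1=CC(=O)C=CC1=O | target

**Step count**

Total: 5 steps. Longest linear sequence: 5 steps (from 1 and 2 to 12).

**Steps most likely to fail, with fallbacks**

Step 5 (key step). The ketene may close through its five-membered mode, or the diradical may take hydrogen from the solvent or oligomerise instead of accepting the hydroxyl hydrogen; prolonged heating may also degrade the electrophilic quinone. The fallback replaces the diradical pathway by a purely pericyclic one. It sets out from 7 and comes back to the route at 12. Vinylmagnesium bromide is added to 7 (THF, −78 °C) to give 4-ethenyl-4-hydroxy-3-nonadecylcyclobut-2-en-1-one F1. Thermolysis of this carbinol in toluene at 110 °C opens it to a dienylketene that closes by six-electron electrocyclisation and tautomerises to 2-nonadecylbenzene-1,4-diol F2. Oxidation with Ag2O in diethyl ether then gives 12. The regioisomeric vinyl carbinol would give the same hydroquinone.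

Step 3. Hydride delivery may lack chemoselectivity (over-reduction, attack at both carbonyls), or the acid stage may stall before the hydrogen shift and dehydration are complete. The fallback changes the order of events so that both acid steps are simple oxocarbenium-assisted allylic ionisations of the type used in step 2. It sets out from 4 and comes back to the route at 7. The remaining ketone of 4 is reduced 1,2 with iBu2AlH (2.2 equiv, THF, −78 → 0 °C) to 1-nonadecyl-3,4-di(propan-2-yloxy)cyclobut-3-ene-1,2-diol F3 (diastereomer mixture, immaterial). Treatment with conc. HCl in CH2Cl2 then ionises the two allylic hydroxyls in turn, each with hydrolysis of one enol ether, to give 7.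

Step 4. The acetylide may add in conjugate fashion to the unsubstituted ring CH, deprotonate the allylic CH2 of the chain, or add twice. The fallback avoids the free monoalkyl dione. It sets out from 5 and comes back to the route at 12. Reagent 8 is added to the ketone carbonyl of 5 beside the isopropoxy-bearing carbon (THF, −78 °C) to give 4-ethynyl-4-hydroxy-2-nonadecyl-3-(propan-2-yloxy)cyclobut-2-en-1-one F4. 1,2-Reduction of its vinylogous ester carbonyl with iBu2AlH (THF, −78 °C) gives 1-ethynyl-3-nonadecyl-2-(propan-2-yloxy)cyclobut-2-ene-1,4-diol F5. Dilute HCl in THF at 0 °C effects a Stork–Danheiser-type transposition with loss of isopropanol to 4-ethynyl-4-hydroxy-2-nonadecylcyclobut-2-en-1-one F6. This regioisomer of 9 should rearrange to 12 under the conditions of step 5.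

Further compounds
F1 | step 5 | 4-ethenyl-4-hydroxy-3-nonadecylcyclobut-2-en-1-one | CCCCCCCCCCCCCCCCCCCC1=CC(=O)C1(O)C=C
F2 | step 5 | 2-nonadecylbenzene-1,4-diol | CCCCCCCCCCCCCCCCCCCc1cc(O)ccc1O
F3 | step 3 | 1-nonadecyl-3,4-di(propan-2-yloxy)cyclobut-3-ene-1,2-diol | CCCCCCCCCCCCCCCCCCCC1(O)C(O)C(OC(C)C)=C1OC(C)C
F4 | step 4 | 4-ethynyl-4-hydroxy-2-nonadecyl-3-(propan-2-yloxy)cyclobut-2-en-1-one | CCCCCCCCCCCCCCCCCCCC1=C(OC(C)C)C(O)(C#C)C1=O
F5 | step 4 | 1-ethynyl-3-nonadecyl-2-(propan-2-yloxy)cyclobut-2-ene-1,4-diol | CCCCCCCCCCCCCCCCCCCC1=C(OC(C)C)C(O)(C#C)C1O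
F6 | step 4 | 4-ethynyl-4-hydroxy-2-nonadecylcyclobut-2-en-1-one | O=C1C(CCCCCCCCCCCCCCCCCCC)=CC1(O)C#C
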